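Ring C (O1–C2–C3–C4(=O)–C4a–C8a) is a β-aryloxy ketone; its O1–C2–C3–C4 segment is, one oxidation level up at C4, a β-lactone. The route rests on disconnecting the C4–C4a and O1–C8a bonds together: a fully substituted ring A aryllithium (lithium on C4a, fluorine on C8a, lavandulyl on C8) attacks the acyl carbon of an enantiopure 4-aryloxetan-2-one, and the released C2 alkoxide displaces fluoride at C8a. In one flask the four-membered lactone grows by two atoms into the chromanone ring C; the C2–O1 bond is never broken, so the (2S) centre is carried in intact, and the single fluorine fixes the 8-lavandulyl regiochemistry. The (2R)-lavandulyl centre comes from an Evans deconjugative alkylation.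

Key step: step 13

Remark: flavanones with a 2,6-dioxygenated ring B are taken to hold their C2 configuration in cold neutral or mildly acidic media but not in base (retro-oxa-Michael opening), so ring C is closed in the penultimate step and sees no base afterwards.

Step 1
Reactants: 1 (S)-4-benzyloxazolidin-2-one; 2 3-methylbut-2-enoyl chloride
Product: 4 (S)-4-benzyl-3-(3-methylbut-2-enoyl)oxazolidin-2-one, via lithium oxazolidinide 3 (not isolated)
Conditions: n-BuLi, THF, −78 °C; then 2, −78 → 0 °C
Reagents that add atoms: none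
Why: N-acylation of the lithiated oxazolidinone by the acid chloride (standard formation of an Evans imide) touches no stereocentre.

Step 2
Reactants: 4 (S)-4-benzyl-3-(3-methylbut-2-enoyl)oxazolidin-2-one; 5 1-bromo-3-methylbut-2-ene (prenyl bromide)
Product: 7 (S)-4-benzyl-3-[(2S)-5-methyl-2-(prop-1-en-2-yl)hex-4-enoyl]oxazolidin-2-one, via sodium dienolate 6 (not isolated)
Conditions: NaN(SiMe3)2, THF, −78 °C; then 5, −78 → −40 °C
Reagents that add atoms: none
Why: Evans alkylation in its deconjugative form: γ-deprotonation gives the chelated (Z)-dienolate, which should be alkylated at the α-carbon on the face opposite the C4 benzyl group, setting the (2S) centre (the future C2'' of the lavandulyl group) and leaving the double bond as the isopropenyl group.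

Step 3
Reactants: 7 (S)-4-benzyl-3-[(2S)-5-methyl-2-(prop-1-en-2-yl)hex-4-enoyl]oxazolidin-2-one
Product: 8 (S)-lavandulol, (2S)-5-methyl-2-(prop-1-en-2-yl)hex-4-en-1-ol
Conditions: LiBH4, H2O (1 equiv), Et2O, 0 °C
Reagents that add atoms: none
Why: Reductive cleavage of the imide at the exocyclic acyl group should give the primary alcohol without touching the isolated alkenes, and the stereocentre is no longer α to a carbonyl group afterwards.

Step 4
Reactants: 8 (S)-lavandulol
Product: 9 (S)-lavandulyl iodide, (3S)-3-(iodomethyl)-2,6-dimethylhepta-1,5-diene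
Conditions: I2, PPh3, imidazole, CH2Cl2, 0 °C → rt
Reagents that add atoms: iodine, II
Why: Appel-type iodination proceeds by SN2 at the primary CH2, so the adjacent stereocentre is untouched.

Step 5
Reactants: 10 3-fluoro-5-methoxyphenol
Product: 11 (3-fluoro-5-methoxyphenoxy)tri(propan-2-yl)silane
Conditions: TIPSCl, imidazole, DMF, rt
Reagents that add atoms: chlorotri(propan-2-yl)silane (TIPSCl), CC(C)[Si](Cl)(C(C)C)C(C)C
Why: Silylation of the phenol installs a bulky, non-coordinating ether that shields both ring positions flanking it in the next step.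

Step 6
Reactants: 11 (3-fluoro-5-methoxyphenoxy)tri(propan-2-yl)silane
Product: 13 (3-fluoro-4-iodo-5-methoxyphenoxy)tri(propan-2-yl)silane, via aryllithium 12 (not isolated)
Conditions: n-BuLi, THF, −78 °C; then I2, −78 °C
Reagents that add atoms: iodine, II
Why: Directed ortho-metalation: the C–H between F and OMe is the only ring position that is acidified by fluorine and not flanked by the OTIPS group, so lithiation and iodine quench should be regioselective.

Step 7
Reactants: 9 (S)-lavandulyl iodide; 13 (3-fluoro-4-iodo-5-methoxyphenoxy)tri(propan-2-yl)silane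
Product: 15 {3-fluoro-5-methoxy-4-[(2R)-5-methyl-2-(prop-1-en-2-yl)hex-4-en-1-yl]phenoxy}tri(propan-2-yl)silane, via (S)-lavandulylzinc iodide 14 (not isolated)
Conditions: Zn, LiCl, THF, 40 °C; then 13, Pd(OAc)2, SPhos, THF, 50 °C
Reagents that add atoms: none
Why: Negishi coupling: zinc insertion at the primary carbon leaves the β-stereocentre untouched, and Pd(OAc)2/SPhos should couple a primary alkylzinc with a di-ortho-substituted aryl iodide faster than β-hydride elimination (the descriptor changes from S to R only through the priority change).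

Step 8
Reactants: 15 {3-fluoro-5-methoxy-4-[(2R)-5-methyl-2-(prop-1-en-2-yl)hex-4-en-1-yl]phenoxy}tri(propan-2-yl)silane
Product: 17 1-fluoro-3-methoxy-5-(methoxymethoxy)-2-[(2R)-5-methyl-2-(prop-1-en-2-yl)hex-4-en-1-yl]benzene, via tetrabutylammonium phenoxide 16 (not isolated)
Conditions: Bu4NF, THF, 0 °C; then MOMCl, 0 °C → rt
Reagents that add atoms: chloromethyl methyl ether (MOMCl), COCCl
Why: Fluoride cleaves the aryl silyl ether and the ammonium phenoxide is O-alkylated in the same flask (Williamson-type), exchanging the blocking group for an acid-labile MOM ether that no longer shields the neighbouring C–H.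

Step 9
Reactants: 18 2,6-dihydroxybenzaldehyde
Product: 19 2,6-bis(methoxymethoxy)benzaldehyde
Conditions: MOMCl, i-Pr2NEt, CH2Cl2, 0 °C → rt
Reagents that add atoms: chloromethyl methyl ether (MOMCl), COCCl
Why: Double O-alkylation protects both ring B phenols as ethers that tolerate organolithium reagents and leave together with the ring A MOM group at the end.

Step 10
Reactants: 19 2,6-bis(methoxymethoxy)benzaldehyde; 20 (S)-2-hydroxy-1,2,2-triphenylethyl acetate ((S)-HYTRA)
Product: 22 (1S)-2-hydroxy-1,2,2-triphenylethyl (3S)-3-[2,6-bis(methoxymethoxy)phenyl]-3-hydroxypropanoate, via dilithiated (S)-HYTRA 21 (not isolated)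
Conditions: LiN(i-Pr)2 (2 equiv), THF, −78 → 0 °C; then 19, THF/2-methylbutane, −125 °C; aq NH4Cl
Reagents that add atoms: none
Why: Auxiliary-controlled acetate aldol addition: the doubly deprotonated (S)-triphenylglycol acetate should add to one aldehyde face to give the (3S)-carbinol (aryl outranks CH2CO2R), and the crystalline adduct can be enriched by recrystallisation.

Step 11
Reactants: 22 (1S)-2-hydroxy-1,2,2-triphenylethyl (3S)-3-[2,6-bis(methoxymethoxy)phenyl]-3-hydroxypropanoate
Product: 23 (3S)-3-[2,6-bis(methoxymethoxy)phenyl]-3-hydroxypropanoic acid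
Conditions: KOH, MeOH/H2O, 25 °C; then 1 M HCl to pH 4, 0 °C
Reagents that add atoms: potassium hydroxide, [K+].[OH-]
Why: Saponification of the ester releases the β-hydroxy acid and the triphenylethanediol without breaking a bond at C3; the MOM ethers are stable to base and to brief cold acidification.

Step 12
Reactants: 23 (3S)-3-[2,6-bis(methoxymethoxy)phenyl]-3-hydroxypropanoic acid
Product: 24 (4S)-4-[2,6-bis(methoxymethoxy)phenyl]oxetan-2-one
Conditions: PhSO2Cl, pyridine, 0 °C
Reagents that add atoms: none
Why: β-Lactonisation by carboxyl activation: the β-hydroxyl attacks the mixed carboxylic–sulfonic anhydride (4-exo-trig), so the C3–O bond is not broken and the configuration is retained; the lactone is kept cold and used at once.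

Step 13
Reactants: 17 1-fluoro-3-methoxy-5-(methoxymethoxy)-2-[(2R)-5-methyl-2-(prop-1-en-2-yl)hex-4-en-1-yl]benzene; 24 (4S)-4-[2,6-bis(methoxymethoxy)phenyl]oxetan-2-one
Product: 27 (2S)-2-[2,6-bis(methoxymethoxy)phenyl]-7-methoxy-5-(methoxymethoxy)-8-[(2R)-5-methyl-2-(prop-1-en-2-yl)hex-4-en-1-yl]chroman-4-one, via aryllithium 25 (not isolated), via lithium keto alkoxide 26 (not isolated)
Conditions: lithium 2,2,6,6-tetramethylpiperidide (LiTMP), THF, −78 °C; then 24, −78 °C; then DMPU, −78 → 0 °C
Reagents that add atoms: none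
Why: LiTMP removes the only fluorine-activated ring proton left in 17 (C4a–H, flanked by F and OMOM) to give 25, which adds to the strained lactone carbonyl; the tetrahedral intermediate collapses with acyl–oxygen cleavage to the lithium β-keto alkoxide 26, whose oxygen then adds to C8a and expels fluoride in an SNAr step activated by the ortho C4 carbonyl. The closest known reaction types are the acyl–oxygen opening of β-lactones by organolithiums to β-hydroxy ketones and the alkoxide SNAr cyclisation of 2-fluoroaryl ketones to chromanones; together they insert C4a–C8a into the lactone O1–C4 bond, a two-atom ring expansion from four to six members. Ring C closes by O1–C8a bond formation as an addition–elimination at an sp2 carbon, formally a 6-endo-trig conjugate addition to the C8a=C4a–C4=O vinylogous acyl fluoride followed by loss of fluoride. No stereocentre is created: C2 is the lactone C4, none of its bonds is broken, so the (S) configuration is carried over, and C2'' is remote. The step needs acyl attack instead of enolisation or alkyl–oxygen attack (hard aryllithium at −78 °C, inverse addition, no excess base), a single addition (the di-ortho-substituted ketone in 26 is shielded) and ring closure faster than retro-aldol cleavage of 26 (DMPU, no warming above 0 °C, cold neutral quench). The regiochemistry of ring closure is secured by the substrate because C8a carries the only leaving group, so a 6-lavandulyl isomer cannot form.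

Step 14
Reactants: 27 (2S)-2-[2,6-bis(methoxymethoxy)phenyl]-7-methoxy-5-(methoxymethoxy)-8-[(2R)-5-methyl-2-(prop-1-en-2-yl)hex-4-en-1-yl]chroman-4-one
Product: 28 Exiguaflavanone B
Conditions: HCl (1.25 M in MeOH), MeOH, 25 °C
Reagents that add atoms: none
Why: Acid-catalysed acetal exchange should remove the three MOM ethers without base, so retro-oxa-Michael opening of ring C (the pathway that would epimerise C2) is avoided, and the lavandulyl alkenes have no neighbouring free phenol to cyclise onto.

Compound list
1 | (S)-4-benzyloxazolidin-2-one | O=C1OC[C@H](Cc2ccccc2)N1 | starting material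
2 | 3-methylbut-2-enoyl chloride | CC(C)=CC(=O)Cl | starting material
3 | lithium (S)-4-benzyl-2-oxooxazolidin-3-ide | O=C1OC[C@H](Cc2ccccc2)N1[Li] | intermediate
4 | (S)-4-benzyl-3-(3-methylbut-2-enoyl)oxazolidin-2-one | O=C1OC[C@H](Cc2ccccc2)N1C(=O)C=C(C)C | intermediate
5 | 1-bromo-3-methylbut-2-ene (prenyl bromide) | CC(C)=CCBr | starting material
6 | sodium (Z)-dienolate of 4 | O=C1OC[C@H](Cc2ccccc2)N1/C(O[Na])=C/C(C)=C | intermediate
7 | (S)-4-benzyl-3-[(2S)-5-methyl-2-(prop-1-en-2-yl)hex-4-enoyl]oxazolidin-2-one | O=C1OC[C@H](Cc2ccccc2)N1C(=O)[C@@H](CC=C(C)C)C(C)=C | intermediate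
8 | (S)-lavandulol, (2S)-5-methyl-2-(prop-1-en-2-yl)hex-4-en-1-ol | C=C(C)[C@H](CC=C(C)C)CO | intermediate
9 | (S)-lavandulyl iodide, (3S)-3-(iodomethyl)-2,6-dimethylhepta-1,5-diene | C=C(C)[C@H](CC=C(C)C)CI | intermediate
10 | 3-fluoro-5-methoxyphenol | COc1cc(O)cc(F)c1 | starting material
11 | (3-fluoro-5-methoxyphenoxy)tri(propan-2-yl)silane | COc1cc(F)cc(O[Si](C(C)C)(C(C)C)C(C)C)c1 | intermediate
12 | [2-fluoro-6-methoxy-4-(triisopropylsilyloxy)phenyl]lithium | COc1cc(O[Si](C(C)C)(C(C)C)C(C)C)cc(F)c1[Li] | intermediate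
13 | (3-fluoro-4-iodo-5-methoxyphenoxy)tri(propan-2-yl)silane | COc1cc(O[Si](C(C)C)(C(C)C)C(C)C)cc(F)c1I | intermediate
14 | (S)-lavandulylzinc iodide | C=C(C)[C@H](CC=C(C)C)C[Zn]I | intermediate
15 | {3-fluoro-5-methoxy-4-[(2R)-5-methyl-2-(prop-1-en-2-yl)hex-4-en-1-yl]phenoxy}tri(propan-2-yl)silane | C=C(C)[C@H](CC=C(C)C)Cc1c(F)cc(O[Si](C(C)C)(C(C)C)C(C)C)cc1OC | intermediate
16 | tetrabutylammonium 3-fluoro-5-methoxy-4-[(2R)-5-methyl-2-(prop-1-en-2-yl)hex-4-en-1-yl]phenoxide | C=C(C)[C@H](CC=C(C)C)Cc1c(F)cc([O-])cc1OC.CCCC[N+](CCCC)(CCCC)CCCC | intermediate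
17 | 1-fluoro-3-methoxy-5-(methoxymethoxy)-2-[(2R)-5-methyl-2-(prop-1-en-2-yl)hex-4-en-1-yl]benzene | C=C(C)[C@H](CC=C(C)C)Cc1c(F)cc(OCOC)cc1OC | intermediate
18 | 2,6-dihydroxybenzaldehyde | O=Cc1c(O)cccc1O | starting material
19 | 2,6-bis(methoxymethoxy)benzaldehyde | COCOc1cccc(OCOC)c1C=O | intermediate
20 | (S)-2-hydroxy-1,2,2-triphenylethyl acetate ((S)-HYTRA) | CC(=O)O[C@@H](c1ccccc1)C(O)(c1ccccc1)c1ccccc1 | starting material
21 | dilithiated (S)-HYTRA (lithium enolate, lithium alkoxide) | [Li]OC(=C)O[C@@H](c1ccccc1)C(O[Li])(c1ccccc1)c1ccccc1 | intermediate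
22 | (1S)-2-hydroxy-1,2,2-triphenylethyl (3S)-3-[2,6-bis(methoxymethoxy)phenyl]-3-hydroxypropanoate | COCOc1cccc(OCOC)c1[C@@H](O)CC(=O)O[C@@H](c1ccccc1)C(O)(c1ccccc1)c1ccccc1 | intermediate
23 | (3S)-3-[2,6-bis(methoxymethoxy)phenyl]-3-hydroxypropanoic acid | COCOc1cccc(OCOC)c1[C@@H](O)CC(=O)O | intermediate
24 | (4S)-4-[2,6-bis(methoxymethoxy)phenyl]oxetan-2-one | COCOc1cccc(OCOC)c1[C@@H]1CC(=O)O1 | intermediate
25 | {2-fluoro-4-methoxy-6-(methoxymethoxy)-3-[(2R)-5-methyl-2-(prop-1-en-2-yl)hex-4-en-1-yl]phenyl}lithium | C=C(C)[C@H](CC=C(C)C)Cc1c(F)c([Li])c(OCOC)cc1OC | intermediate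
26 | lithium (1S)-1-[2,6-bis(methoxymethoxy)phenyl]-3-{2-fluoro-4-methoxy-6-(methoxymethoxy)-3-[(2R)-5-methyl-2-(prop-1-en-2-yl)hex-4-en-1-yl]phenyl}-3-oxopropan-1-olate | C=C(C)[C@H](CC=C(C)C)Cc1c(F)c(C(=O)C[C@H](O[Li])c2c(OCOC)cccc2OCOC)c(OCOC)cc1OC | intermediate
27 | (2S)-2-[2,6-bis(methoxymethoxy)phenyl]-7-methoxy-5-(methoxymethoxy)-8-[(2R)-5-methyl-2-(prop-1-en-2-yl)hex-4-en-1-yl]chroman-4-one | C=C(C)[C@H](CC=C(C)C)Cc1c(OC)cc(OCOC)c2c1O[C@H](c1c(OCOC)cccc1OCOC)CC2=O | intermediate
28 | Exiguaflavanone B, (2S)-2-(2,6-dihydroxyphenyl)-5-hydroxy-7-methoxy-8-[(2R)-5-methyl-2-(prop-1-en-2-yl)hex-4-en-1-yl]chroman-4-one | C=C(C)[C@H](CC=C(C)C)Cc1c(OC)cc(O)c2c1O[C@H](c1c(O)cccc1O)CC2=O | target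

Total step count: 14. Longest linear sequence: 8 steps (steps 1, 2, 3, 4, 7, 8, 13, 14).

Steps most likely to fail

Step 13. The lithium β-keto alkoxide may revert by retro-aldol cleavage and recombine, or the hindered aryllithium may enolise the lactone, faster than fluoride is displaced; either would erode the C2 configuration or the conversion. The fallback sets out from 17 and 24 and keeps the lactone as acyl donor but separates the two events. 17 is lithiated and added to 24 at −78 °C as before, and the alkoxide is capped in the same flask with Et3SiOTf to give the triethylsilyloxy ketone F1, which is isolated. Bu4NF in THF at −40 → 0 °C then releases a lithium-free ammonium alkoxide that should close onto C8a at once. The fallback comes back to the route at 27.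

Step 12. The benzylic C–O bond, flanked by two ortho alkoxy donors, may ionise in the activated acid or in the lactone itself, leading to decarboxylation to the styrene or to loss of configuration. The fallback sets out from 23 and bypasses the four-membered ring with an open-chain acyl donor. 23 is converted into the Weinreb amide F2 (MeNHOMe·HCl, EDC·HCl, HOBt, N-methylmorpholine) and silylated to the tert-butyldimethylsilyl ether F3 (t-BuMe2SiOTf, 2,6-lutidine). Aryllithium 25, made from 17 with LiTMP as in the route, is acylated by F3 to give the silyloxy ketone F4. Bu4NF in THF then triggers desilylation and SNAr ring closure, and the fallback comes back to the route at 27.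

Step 10. The bulky dianion may add to the di-ortho-substituted, electron-rich aldehyde with poor facial selectivity or low conversion. The fallback sets out from 19 and sets C3 by catalyst-controlled reduction instead of an auxiliary-controlled C–C bond formation. Roskamp homologation (ethyl diazoacetate, SnCl2, CH2Cl2) gives the β-keto ester F5. Noyori hydrogenation with RuCl2[(R)-BINAP] and H2 in EtOH should give the (3S)-hydroxy ester F6. Hydrolysis with LiOH in THF/H2O comes back to the route at 23.

Further compounds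
F1 | step 13 | (3S)-3-[2,6-bis(methoxymethoxy)phenyl]-1-{2-fluoro-4-methoxy-6-(methoxymethoxy)-3-[(2R)-5-methyl-2-(prop-1-en-2-yl)hex-4-en-1-yl]phenyl}-3-(triethylsilyloxy)propan-1-one | C=C(C)[C@H](CC=C(C)C)Cc1c(F)c(C(=O)C[C@H](O[Si](CC)(CC)CC)c2c(OCOC)cccc2OCOC)c(OCOC)cc1OC
F2 | step 12 | (3S)-3-[2,6-bis(methoxymethoxy)phenyl]-3-hydroxy-N-methoxy-N-methylpropanamide | COCOc1cccc(OCOC)c1[C@@H](O)CC(=O)N(C)OC
F3 | step 12 | (3S)-3-[2,6-bis(methoxymethoxy)phenyl]-3-(tert-butyldimethylsilyloxy)-N-methoxy-N-methylpropanamide | COCOc1cccc(OCOC)c1[C@@H](O[Si](C)(C)C(C)(C)C)CC(=O)N(C)OC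
F4 | step 12 | (3S)-3-[2,6-bis(methoxymethoxy)phenyl]-3-(tert-butyldimethylsilyloxy)-1-{2-fluoro-4-methoxy-6-(methoxymethoxy)-3-[(2R)-5-methyl-2-(prop-1-en-2-yl)hex-4-en-1-yl]phenyl}propan-1-one | C=C(C)[C@H](CC=C(C)C)Cc1c(F)c(C(=O)C[C@H](O[Si](C)(C)C(C)(C)C)c2c(OCOC)cccc2OCOC)c(OCOC)cc1OC
F5 | step 10 | ethyl 3-[2,6-bis(methoxymethoxy)phenyl]-3-oxopropanoate | CCOC(=O)CC(=O)c1c(OCOC)cccc1OCOC
F6 | step 10 | ethyl (3S)-3-[2,6-bis(methoxymethoxy)phenyl]-3-hydroxypropanoate | CCOC(=O)C[C@H](O)c1c(OCOC)cccc1OCOC
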